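**Plan**
- Retrosynthetic cuts, in order: the three O–Si bonds; the C4–C4a aryl ketone bond of ring C; the O1–C2 aryl ether bond; the ring B C1'–C2 bond and the aryl–prenyl bonds.
- Enabling feature (flavanone numbering): ring C (O1, C2, C3, C4, C4a, C8a) is an aryl ketone fused to ring A, and C4–C4a joins the carbonyl carbon to the ring A carbon ortho to O1. An open-chain 3-aryloxy-2-silyloxypropanamide that already carries C2 and C3 can therefore be closed at this bond without touching either centre.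
- Forward order: ring B cinnamyl alcohol (double C-prenylation, Heck, reduction) and its epoxide; ring A bromophenol by O-tert-prenylation and Claisen rearrangement; ether union at C2; chain oxidation to the N-methoxy-N-methylamide; ring C closed last; desilylation.
- Stereochemistry: C3 comes from a Sharpless epoxidation (L-(+)-tartrate); C2 comes from SN2 inversion when the ring A phenol opens the epoxide at the benzylic carbon. Both are spectators afterwards.

Key step: step 14

Abbreviations: TBS = tert-butyldimethylsilyl, TBSO = tert-butyldimethylsilyloxy, prenyl = 3-methylbut-2-enyl, CDI = 1,1'-carbonyldiimidazole.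

Remark (assumption): carbonate 12 is treated as a purchased reagent, and the facial sense of step 5 is taken from (E)-cinnamyl alcohol, for which L-(+)-tartrate gives the (2S,3S)-epoxide.

**Route**

Step 1
Reactants: 1 4-iodophenol; 2 1-bromo-3-methylbut-2-ene (prenyl bromide)
Product: 4 4-iodo-2,6-diprenylphenol, via 4-iodo-2-prenylphenol 3 (not isolated)
Conditions: prenyl bromide (2.2 equiv in all), KOH (2.5 equiv), H2O, rt
Reagents that add atoms: 1-bromo-3-methylbut-2-ene (second equivalent), CC(C)=CCBr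
Why: Ortho-C-alkylation of a phenoxide in water, where hydrogen bonding to the phenoxide oxygen steers the allylic bromide to carbon and iodine blocks the para position, so the first equivalent gives monoprenylphenol 3 and its phenoxide is alkylated by the second equivalent at the remaining ortho carbon.

Step 2
Reactants: 4 4-iodo-2,6-diprenylphenol; 5 methyl acrylate
Product: 6 methyl (E)-3-(4-hydroxy-3,5-diprenylphenyl)prop-2-enoate
Conditions: Pd(OAc)2 (cat.), P(o-tol)3, Et3N, MeCN, 80 °C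
Reagents that add atoms: none
Why: Mizoroki–Heck reaction, in which zerovalent palladium inserts into the aryl iodide and syn insertion of the acrylate followed by syn β-hydride elimination gives the (E)-cinnamate, the trisubstituted prenyl alkenes being too hindered to insert.

Step 3
Reactants: 6 methyl (E)-3-(4-hydroxy-3,5-diprenylphenyl)prop-2-enoate
Product: 7 methyl (E)-3-[3,5-diprenyl-4-(TBSO)phenyl]prop-2-enoate
Conditions: TBSOTf, 2,6-lutidine, CH2Cl2, 0 °C to rt
Reagents that add atoms: tert-butyldimethylsilyl trifluoromethanesulfonate, CC(C)(C)[Si](C)(C)OS(=O)(=O)C(F)(F)F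
Why: O-Silylation of a hindered phenol with the silyl triflate, 2,6-lutidine taking up the triflic acid so that the prenyl groups are not protonated.

Step 4
Reactants: 7 methyl (E)-3-[3,5-diprenyl-4-(TBSO)phenyl]prop-2-enoate
Product: 8 (E)-3-[3,5-diprenyl-4-(TBSO)phenyl]prop-2-en-1-ol
Conditions: i-Bu2AlH, CH2Cl2, −78 °C; aq. potassium sodium tartrate
Reagents that add atoms: none
Why: 1,2-Reduction of an enoate by the aluminium hydride at low temperature gives the allylic alcohol and leaves the aryl silyl ether and the isolated alkenes alone.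

Step 5
Reactants: 8 (E)-3-[3,5-diprenyl-4-(TBSO)phenyl]prop-2-en-1-ol
Product: 9 [(2S,3S)-3-[3,5-diprenyl-4-(TBSO)phenyl]oxiran-2-yl]methanol
Conditions: Ti(O-i-Pr)4 (10 mol%), L-(+)-diisopropyl tartrate (12 mol%), t-BuOOH (in decane), 4 Å molecular sieves, CH2Cl2, −20 °C; non-acidic work-up
Reagents that add atoms: tert-butyl hydroperoxide, CC(C)(C)OO
Why: Sharpless asymmetric epoxidation, in which the chiral complex formed from Ti(O-i-Pr)4 and the tartrate binds the allylic alkoxide and delivers the peroxide oxygen to one face (L-(+)-tartrate gives the 2S,3S epoxide of an (E)-3-arylallyl alcohol), while the prenyl alkenes cannot bind and are not epoxidised.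

Step 6
Reactants: 10 4-bromobenzene-1,3-diol (4-bromoresorcinol)
Product: 11 2-bromo-5-(TBSO)phenol
Conditions: TBSCl (1.0 equiv), imidazole, CH2Cl2, −20 to 0 °C
Reagents that add atoms: tert-butyldimethylsilyl chloride, CC(C)(C)[Si](C)(C)Cl
Why: Regioselective O-silylation, the hydroxyl para to bromine being less hindered and more nucleophilic than the one ortho to bromine, so one equivalent of silyl chloride should protect it preferentially.

Step 7
Reactants: 11 2-bromo-5-(TBSO)phenol; 12 tert-butyl 2-methylbut-3-en-2-yl carbonate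
Product: 13 1-bromo-2-(2-methylbut-3-en-2-yloxy)-4-(TBSO)benzene
Conditions: Pd(PPh3)4 (2 mol%), THF, 0 °C to rt
Reagents that add atoms: none
Why: Palladium-catalysed O-allylation of Tsuji–Trost type, in which zerovalent palladium ionises the tertiary carbonate with loss of CO2 and the phenoxide attacks the more substituted allyl terminus under kinetic control to give the 1,1-dimethylallyl ether, the electron-rich aryl bromide being inert at this temperature.

Step 8
Reactants: 13 1-bromo-2-(2-methylbut-3-en-2-yloxy)-4-(TBSO)benzene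
Product: 15 6-bromo-2-prenyl-3-(TBSO)phenol, via dienone 14 (not isolated)
Conditions: N,N-diethylaniline, 130 °C
Reagents that add atoms: none
Why: Aromatic Claisen rearrangement, whose [3,3] shift inverts the allyl unit so that a linear prenyl group arrives at the only free ortho carbon (the other carries bromine), and tautomerisation of dienone 14 frees exactly the hydroxyl flanked by bromine and prenyl, which differentiates the two resorcinol oxygens.

Step 9
Reactants: 9 [(2S,3S)-3-[3,5-diprenyl-4-(TBSO)phenyl]oxiran-2-yl]methanol; 15 6-bromo-2-prenyl-3-(TBSO)phenol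
Product: 16 (2S,3R)-3-[6-bromo-2-prenyl-3-(TBSO)phenoxy]-3-[3,5-diprenyl-4-(TBSO)phenyl]propane-1,2-diol
Conditions: Ti(O-i-Pr)4 (1.5 equiv), 15 (1.5 equiv), CH2Cl2, rt to 40 °C; aq. potassium sodium tartrate
Reagents that add atoms: none
Why: Ti(O-i-Pr)4-mediated C3-selective opening of a 2,3-epoxy alcohol, in which the phenol attacks the benzylic carbon of the metal-bound epoxy alkoxide anti to the epoxide oxygen, so this carbon (future C2 of the flavanone) is inverted to R while the carbinol carbon (future C3) keeps its configuration.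

Step 10
Reactants: 16 (2S,3R)-3-[6-bromo-2-prenyl-3-(TBSO)phenoxy]-3-[3,5-diprenyl-4-(TBSO)phenyl]propane-1,2-diol
Product: 17 (2S,3R)-3-[6-bromo-2-prenyl-3-(TBSO)phenoxy]-1,2-bis(TBSO)-3-[3,5-diprenyl-4-(TBSO)phenyl]propane
Conditions: TBSOTf (2.5 equiv), 2,6-lutidine, CH2Cl2, −78 to 0 °C
Reagents that add atoms: tert-butyldimethylsilyl trifluoromethanesulfonate, CC(C)(C)[Si](C)(C)OS(=O)(=O)C(F)(F)F
Why: Exhaustive O-silylation of the diol with the silyl triflate, which is reactive enough for the hindered secondary hydroxyl and is kept non-acidic by the lutidine.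

Step 11
Reactants: 17 (2S,3R)-3-[6-bromo-2-prenyl-3-(TBSO)phenoxy]-1,2-bis(TBSO)-3-[3,5-diprenyl-4-(TBSO)phenyl]propane
Product: 18 (2S,3R)-3-[6-bromo-2-prenyl-3-(TBSO)phenoxy]-2-(TBSO)-3-[3,5-diprenyl-4-(TBSO)phenyl]propan-1-ol
Conditions: camphorsulfonic acid (cat.), MeOH/CH2Cl2, 0 °C
Reagents that add atoms: none
Why: Acid-catalysed methanolysis of silyl ethers, which removes the unhindered primary alkyl silyl ether first because secondary alkyl and aryl silyl ethers solvolyse much more slowly under acid.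

Step 12
Reactants: 18 (2S,3R)-3-[6-bromo-2-prenyl-3-(TBSO)phenoxy]-2-(TBSO)-3-[3,5-diprenyl-4-(TBSO)phenyl]propan-1-ol
Product: 20 (2R,3R)-3-[6-bromo-2-prenyl-3-(TBSO)phenoxy]-2-(TBSO)-3-[3,5-diprenyl-4-(TBSO)phenyl]propanoic acid, via aldehyde 19 (not isolated)
Conditions: TEMPO (cat.), PhI(OAc)2, MeCN/H2O, rt
Reagents that add atoms: water, O
Why: Oxoammonium (TEMPO) oxidation of a primary alcohol to aldehyde 19 and, through its hydrate, to the acid under near-neutral conditions that should spare alkenes, silyl ethers and the α-centre (the change of descriptor from 2S to 2R is only a change of priorities).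

Step 13
Reactants: 20 (2R,3R)-3-[6-bromo-2-prenyl-3-(TBSO)phenoxy]-2-(TBSO)-3-[3,5-diprenyl-4-(TBSO)phenyl]propanoic acid
Product: 22 (2R,3R)-3-[6-bromo-2-prenyl-3-(TBSO)phenoxy]-2-(TBSO)-3-[3,5-diprenyl-4-(TBSO)phenyl]-N-methoxy-N-methylpropanamide, via acyl imidazolide 21 (not isolated)
Conditions: CDI, CH2Cl2, rt; then MeNHOMe·HCl, rt
Reagents that add atoms: N,O-dimethylhydroxylamine hydrochloride, CNOC.Cl
Why: Amide formation through an acyl imidazolide, a mild activation with no strong base present, so the α-silyloxy centre should not epimerise and the β-aryloxide should not be eliminated.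

Step 14
Reactants: 22 (2R,3R)-3-[6-bromo-2-prenyl-3-(TBSO)phenoxy]-2-(TBSO)-3-[3,5-diprenyl-4-(TBSO)phenyl]-N-methoxy-N-methylpropanamide
Product: 25 (2R,3R)-8-prenyl-3,7-bis(TBSO)-2-[3,5-diprenyl-4-(TBSO)phenyl]chroman-4-one, via aryllithium 23 (not isolated), via lithium aminal alkoxide 24 (not isolated)
Conditions: t-BuLi (2.1 equiv), THF, −78 °C; aq. NH4Cl, −78 °C to rt
Reagents that add atoms: none
Why: Bromine–lithium exchange at the carbon ortho to the ether oxygen (future C4a) gives aryllithium 23 (the second equivalent of t-BuLi destroys the tert-butyl bromide), and 23 adds to the amide carbonyl to give the lithium-chelated adduct 24, which survives until the cold quench and then collapses to ketone 25, forming the C4–C4a bond. This is a Parham cyclization onto an N-methoxy-N-methylamide, the established way from ortho-halogenated aryl ethers bearing such an amide to chroman-4-ones and related benzo-fused ketones. Ring C (O1, C2, C3, C4, C4a, C8a) closes in the 6-exo-trig mode. No lasting stereocentre is created: C2 (R) and C3 (R) pass through unchanged and the aminal centre of 24 is lost on collapse. The step needs exchange to outrun deprotonation at C3–H, which would expel the C2 aryloxide by β-elimination, and direct addition of t-BuLi to the amide; the C–Br bond ortho to oxygen exchanges very fast at −78 °C, C3–H is shielded by its silyloxy group, and chelated 24 can neither enolise nor accept a second nucleophile. Prenyl alkenes and silyl ethers are inert to the organolithium at this temperature, and the ring A silyloxy group sits para, not ortho, to the lithiated carbon, so no silyl migration to carbon is possible.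

Step 15
Reactants: 25 (2R,3R)-8-prenyl-3,7-bis(TBSO)-2-[3,5-diprenyl-4-(TBSO)phenyl]chroman-4-one
Product: 26 (2R,3R)-3,7-dihydroxy-2-(4-hydroxy-3,5-diprenylphenyl)-8-prenylchroman-4-one
Conditions: HF·pyridine, pyridine, THF, 0 °C to rt
Reagents that add atoms: none
Why: Fluoride-driven cleavage of all three Si–O bonds (global desilylation) under buffered, weakly acidic conditions that should neither protonate the prenyl groups nor open the base-sensitive 3-hydroxychromanone, so the trans-diequatorial C2/C3 pair is retained.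

**Compound list**

1 | 4-iodophenol | Oc1ccc(I)cc1 | starting material
2 | 1-bromo-3-methylbut-2-ene (prenyl bromide) | CC(C)=CCBr | starting material
3 | 4-iodo-2-(3-methylbut-2-enyl)phenol | CC(C)=CCc1cc(I)ccc1O | intermediate
4 | 4-iodo-2,6-bis(3-methylbut-2-enyl)phenol | CC(C)=CCc1cc(I)cc(CC=C(C)C)c1O | intermediate
5 | methyl acrylate | C=CC(=O)OC | starting material
6 | methyl (E)-3-[4-hydroxy-3,5-bis(3-methylbut-2-enyl)phenyl]prop-2-enoate | COC(=O)/C=C/c1cc(CC=C(C)C)c(O)c(CC=C(C)C)c1 | intermediate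
7 | methyl (E)-3-[4-(tert-butyldimethylsilyloxy)-3,5-bis(3-methylbut-2-enyl)phenyl]prop-2-enoate | COC(=O)/C=C/c1cc(CC=C(C)C)c(O[Si](C)(C)C(C)(C)C)c(CC=C(C)C)c1 | intermediate
8 | (E)-3-[4-(tert-butyldimethylsilyloxy)-3,5-bis(3-methylbut-2-enyl)phenyl]prop-2-en-1-ol | OC/C=C/c1cc(CC=C(C)C)c(O[Si](C)(C)C(C)(C)C)c(CC=C(C)C)c1 | intermediate
9 | [(2S,3S)-3-[4-(tert-butyldimethylsilyloxy)-3,5-bis(3-methylbut-2-enyl)phenyl]oxiran-2-yl]methanol | OC[C@@H]1O[C@H]1c1cc(CC=C(C)C)c(O[Si](C)(C)C(C)(C)C)c(CC=C(C)C)c1 | intermediate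
10 | 4-bromobenzene-1,3-diol | Oc1ccc(Br)c(O)c1 | starting material
11 | 2-bromo-5-(tert-butyldimethylsilyloxy)phenol | Oc1cc(O[Si](C)(C)C(C)(C)C)ccc1Br | intermediate
12 | tert-butyl 2-methylbut-3-en-2-yl carbonate | C=CC(C)(C)OC(=O)OC(C)(C)C | starting material
13 | 1-bromo-4-(tert-butyldimethylsilyloxy)-2-(2-methylbut-3-en-2-yloxy)benzene | C=CC(C)(C)Oc1cc(O[Si](C)(C)C(C)(C)C)ccc1Br | intermediate
14 | 2-bromo-5-(tert-butyldimethylsilyloxy)-6-(3-methylbut-2-enyl)cyclohexa-2,4-dien-1-one | O=C1C(Br)=CC=C(O[Si](C)(C)C(C)(C)C)C1CC=C(C)C | intermediate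
15 | 6-bromo-3-(tert-butyldimethylsilyloxy)-2-(3-methylbut-2-enyl)phenol | CC(C)=CCc1c(O)c(Br)ccc1O[Si](C)(C)C(C)(C)C | intermediate
16 | (2S,3R)-3-[6-bromo-3-(tert-butyldimethylsilyloxy)-2-(3-methylbut-2-enyl)phenoxy]-3-[4-(tert-butyldimethylsilyloxy)-3,5-bis(3-methylbut-2-enyl)phenyl]propane-1,2-diol | OC[C@H](O)[C@@H](c1cc(CC=C(C)C)c(O[Si](C)(C)C(C)(C)C)c(CC=C(C)C)c1)Oc1c(Br)ccc(O[Si](C)(C)C(C)(C)C)c1CC=C(C)C | intermediate
17 | (2S,3R)-3-[6-bromo-3-(tert-butyldimethylsilyloxy)-2-(3-methylbut-2-enyl)phenoxy]-1,2-bis(tert-butyldimethylsilyloxy)-3-[4-(tert-butyldimethylsilyloxy)-3,5-bis(3-methylbut-2-enyl)phenyl]propane | CC(C)(C)[Si](C)(C)OC[C@H](O[Si](C)(C)C(C)(C)C)[C@@H](c1cc(CC=C(C)C)c(O[Si](C)(C)C(C)(C)C)c(CC=C(C)C)c1)Oc1c(Br)ccc(O[Si](C)(C)C(C)(C)C)c1CC=C(C)C | intermediate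
18 | (2S,3R)-3-[6-bromo-3-(tert-butyldimethylsilyloxy)-2-(3-methylbut-2-enyl)phenoxy]-2-(tert-butyldimethylsilyloxy)-3-[4-(tert-butyldimethylsilyloxy)-3,5-bis(3-methylbut-2-enyl)phenyl]propan-1-ol | OC[C@H](O[Si](C)(C)C(C)(C)C)[C@@H](c1cc(CC=C(C)C)c(O[Si](C)(C)C(C)(C)C)c(CC=C(C)C)c1)Oc1c(Br)ccc(O[Si](C)(C)C(C)(C)C)c1CC=C(C)C | intermediate
19 | (2R,3R)-3-[6-bromo-3-(tert-butyldimethylsilyloxy)-2-(3-methylbut-2-enyl)phenoxy]-2-(tert-butyldimethylsilyloxy)-3-[4-(tert-butyldimethylsilyloxy)-3,5-bis(3-methylbut-2-enyl)phenyl]propanal | O=C[C@H](O[Si](C)(C)C(C)(C)C)[C@@H](c1cc(CC=C(C)C)c(O[Si](C)(C)C(C)(C)C)c(CC=C(C)C)c1)Oc1c(Br)ccc(O[Si](C)(C)C(C)(C)C)c1CC=C(C)C | intermediate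
20 | (2R,3R)-3-[6-bromo-3-(tert-butyldimethylsilyloxy)-2-(3-methylbut-2-enyl)phenoxy]-2-(tert-butyldimethylsilyloxy)-3-[4-(tert-butyldimethylsilyloxy)-3,5-bis(3-methylbut-2-enyl)phenyl]propanoic acid | OC(=O)[C@H](O[Si](C)(C)C(C)(C)C)[C@@H](c1cc(CC=C(C)C)c(O[Si](C)(C)C(C)(C)C)c(CC=C(C)C)c1)Oc1c(Br)ccc(O[Si](C)(C)C(C)(C)C)c1CC=C(C)C | intermediate
21 | (2R,3R)-3-[6-bromo-3-(tert-butyldimethylsilyloxy)-2-(3-methylbut-2-enyl)phenoxy]-2-(tert-butyldimethylsilyloxy)-3-[4-(tert-butyldimethylsilyloxy)-3,5-bis(3-methylbut-2-enyl)phenyl]-1-(imidazol-1-yl)propan-1-one | O=C(n1ccnc1)[C@H](O[Si](C)(C)C(C)(C)C)[C@@H](c1cc(CC=C(C)C)c(O[Si](C)(C)C(C)(C)C)c(CC=C(C)C)c1)Oc1c(Br)ccc(O[Si](C)(C)C(C)(C)C)c1CC=C(C)C | intermediate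
22 | (2R,3R)-3-[6-bromo-3-(tert-butyldimethylsilyloxy)-2-(3-methylbut-2-enyl)phenoxy]-2-(tert-butyldimethylsilyloxy)-3-[4-(tert-butyldimethylsilyloxy)-3,5-bis(3-methylbut-2-enyl)phenyl]-N-methoxy-N-methylpropanamide | CON(C)C(=O)[C@H](O[Si](C)(C)C(C)(C)C)[C@@H](c1cc(CC=C(C)C)c(O[Si](C)(C)C(C)(C)C)c(CC=C(C)C)c1)Oc1c(Br)ccc(O[Si](C)(C)C(C)(C)C)c1CC=C(C)C | intermediate
23 | (2R,3R)-3-[3-(tert-butyldimethylsilyloxy)-6-lithio-2-(3-methylbut-2-enyl)phenoxy]-2-(tert-butyldimethylsilyloxy)-3-[4-(tert-butyldimethylsilyloxy)-3,5-bis(3-methylbut-2-enyl)phenyl]-N-methoxy-N-methylpropanamide | CON(C)C(=O)[C@H](O[Si](C)(C)C(C)(C)C)[C@@H](c1cc(CC=C(C)C)c(O[Si](C)(C)C(C)(C)C)c(CC=C(C)C)c1)Oc1c([Li])ccc(O[Si](C)(C)C(C)(C)C)c1CC=C(C)C | intermediate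
24 | lithium (2R,3R)-3,7-bis(tert-butyldimethylsilyloxy)-2-[4-(tert-butyldimethylsilyloxy)-3,5-bis(3-methylbut-2-enyl)phenyl]-4-[methoxy(methyl)amino]-8-(3-methylbut-2-enyl)chroman-4-olate (C4 configuration undefined) | CON(C)C1(O[Li])c2ccc(O[Si](C)(C)C(C)(C)C)c(CC=C(C)C)c2O[C@H](c2cc(CC=C(C)C)c(O[Si](C)(C)C(C)(C)C)c(CC=C(C)C)c2)[C@H]1O[Si](C)(C)C(C)(C)C | intermediate
25 | (2R,3R)-3,7-bis(tert-butyldimethylsilyloxy)-2-[4-(tert-butyldimethylsilyloxy)-3,5-bis(3-methylbut-2-enyl)phenyl]-8-(3-methylbut-2-enyl)chroman-4-one | O=C1c2ccc(O[Si](C)(C)C(C)(C)C)c(CC=C(C)C)c2O[C@H](c2cc(CC=C(C)C)c(O[Si](C)(C)C(C)(C)C)c(CC=C(C)C)c2)[C@H]1O[Si](C)(C)C(C)(C)C | intermediate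
26 | (2R,3R)-3,7-dihydroxy-2-[4-hydroxy-3,5-bis(3-methylbut-2-enyl)phenyl]-8-(3-methylbut-2-enyl)chroman-4-one | CC(C)=CCc1cc([C@H]2Oc3c(ccc(O)c3CC=C(C)C)C(=O)[C@@H]2O)cc(CC=C(C)C)c1O | target

**Count**

Total steps: 15. Longest linear sequence: 12 (steps 1–5 and 9–15); the ring A branch (steps 6–8) joins at step 9.

**Steps most likely to fail**

1. Step 9. The doubly ortho-substituted phenol may attack too slowly, so that isopropoxide transfer from Ti(O-i-Pr)4 competes. The electron-rich benzylic epoxide, already delicate to isolate in step 5, may also ionise, which would erode the inversion at the benzylic carbon. The fallback makes the ether bond on a carbonyl-deactivated epoxide and avoids the epoxy alcohol altogether. It sets out from ester 7 and returns at amide 22, replacing steps 4, 5 and 9–13. Ester 7 would be converted with MeNHOMe·HCl and i-PrMgCl (THF, −20 °C) into (E)-N-methoxy-N-methyl-3-[3,5-diprenyl-4-(TBSO)phenyl]prop-2-enamide F1. Nucleophilic asymmetric epoxidation with t-BuOOH under Sm(O-i-Pr)3/(S)-BINOL/Ph3As=O (THF, 4 Å molecular sieves, rt) attacks only the electron-poor alkene and should give (2R,3S)-N-methoxy-N-methyl-3-[3,5-diprenyl-4-(TBSO)phenyl]oxirane-2-carboxamide F2; (S)-BINOL is expected to give this sense, and the ligand antipode would be used otherwise. SN2 opening of F2 at the benzylic carbon by the potassium salt of phenol 15 (K2CO3, MeCN, 50 °C) should give (2R,3R)-3-[6-bromo-2-prenyl-3-(TBSO)phenoxy]-2-hydroxy-N-methoxy-N-methyl-3-[3,5-diprenyl-4-(TBSO)phenyl]propanamide F3 with inversion. Silylation of F3 (TBSOTf, 2,6-lutidine) gives 22.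

2. Step 14. Deprotonation at C3–H with β-elimination of the aryloxide, or direct addition of the alkyllithium to the amide, may compete with halogen–lithium exchange. The fallback sets out from acid 20 and returns at ketone 25, omitting step 13. Acid 20 in THF at −78 °C would be treated with t-BuLi (3.1 equiv). The first equivalent forms the carboxylate and the next two effect the exchange, giving lithium (2R,3R)-3-[6-lithio-2-prenyl-3-(TBSO)phenoxy]-2-(TBSO)-3-[3,5-diprenyl-4-(TBSO)phenyl]propanoate F4. A carboxylate is neither enolised nor attacked by t-BuLi under these conditions. On warming to −20 °C, F4 should cyclise in the manner of the classical Parham cyclization of ortho-bromoaryl carboxylic acids to dilithium (2R,3R)-8-prenyl-3,7-bis(TBSO)-2-[3,5-diprenyl-4-(TBSO)phenyl]chromane-4,4-diolate F5. Aqueous NH4Cl then releases 25.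

3. Step 11. The methanolysis may not discriminate cleanly between the primary and secondary silyl ethers, an aryl silyl ether may be lost alongside, or the benzylic aryl ether may solvolyse under acid. The fallback uses orthogonal protection instead of selective desilylation. It sets out from diol 16 and returns at alcohol 18, replacing steps 10 and 11. Selective acylation of the primary hydroxyl (pivaloyl chloride, pyridine, CH2Cl2, 0 °C) would give [(2S,3R)-3-[6-bromo-2-prenyl-3-(TBSO)phenoxy]-2-hydroxy-3-[3,5-diprenyl-4-(TBSO)phenyl]propyl] 2,2-dimethylpropanoate F6. Silylation (TBSOTf, 2,6-lutidine) would give [(2S,3R)-3-[6-bromo-2-prenyl-3-(TBSO)phenoxy]-2-(TBSO)-3-[3,5-diprenyl-4-(TBSO)phenyl]propyl] 2,2-dimethylpropanoate F7. Reductive removal of the pivalate (i-Bu2AlH, CH2Cl2, −78 °C) gives 18.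

**Further compounds**

F1 | step 9 | (E)-3-[4-(tert-butyldimethylsilyloxy)-3,5-bis(3-methylbut-2-enyl)phenyl]-N-methoxy-N-methylprop-2-enamide | CON(C)C(=O)/C=C/c1cc(CC=C(C)C)c(O[Si](C)(C)C(C)(C)C)c(CC=C(C)C)c1
F2 | step 9 | (2R,3S)-3-[4-(tert-butyldimethylsilyloxy)-3,5-bis(3-methylbut-2-enyl)phenyl]-N-methoxy-N-methyloxirane-2-carboxamide | CON(C)C(=O)[C@@H]1O[C@H]1c1cc(CC=C(C)C)c(O[Si](C)(C)C(C)(C)C)c(CC=C(C)C)c1
F3 | step 9 | (2R,3R)-3-[6-bromo-3-(tert-butyldimethylsilyloxy)-2-(3-methylbut-2-enyl)phenoxy]-3-[4-(tert-butyldimethylsilyloxy)-3,5-bis(3-methylbut-2-enyl)phenyl]-2-hydroxy-N-methoxy-N-methylpropanamide | CON(C)C(=O)[C@H](O)[C@@H](c1cc(CC=C(C)C)c(O[Si](C)(C)C(C)(C)C)c(CC=C(C)C)c1)Oc1c(Br)ccc(O[Si](C)(C)C(C)(C)C)c1CC=C(C)C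
F4 | step 14 | lithium (2R,3R)-3-[3-(tert-butyldimethylsilyloxy)-6-lithio-2-(3-methylbut-2-enyl)phenoxy]-2-(tert-butyldimethylsilyloxy)-3-[4-(tert-butyldimethylsilyloxy)-3,5-bis(3-methylbut-2-enyl)phenyl]propanoate | [Li]OC(=O)[C@H](O[Si](C)(C)C(C)(C)C)[C@@H](c1cc(CC=C(C)C)c(O[Si](C)(C)C(C)(C)C)c(CC=C(C)C)c1)Oc1c([Li])ccc(O[Si](C)(C)C(C)(C)C)c1CC=C(C)C
F5 | step 14 | dilithium (2R,3R)-3,7-bis(tert-butyldimethylsilyloxy)-2-[4-(tert-butyldimethylsilyloxy)-3,5-bis(3-methylbut-2-enyl)phenyl]-8-(3-methylbut-2-enyl)chromane-4,4-diolate | [Li]OC1(O[Li])c2ccc(O[Si](C)(C)C(C)(C)C)c(CC=C(C)C)c2O[C@H](c2cc(CC=C(C)C)c(O[Si](C)(C)C(C)(C)C)c(CC=C(C)C)c2)[C@H]1O[Si](C)(C)C(C)(C)C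
F6 | step 11 | [(2S,3R)-3-[6-bromo-3-(tert-butyldimethylsilyloxy)-2-(3-methylbut-2-enyl)phenoxy]-3-[4-(tert-butyldimethylsilyloxy)-3,5-bis(3-methylbut-2-enyl)phenyl]-2-hydroxypropyl] 2,2-dimethylpropanoate | CC(C)(C)C(=O)OC[C@H](O)[C@@H](c1cc(CC=C(C)C)c(O[Si](C)(C)C(C)(C)C)c(CC=C(C)C)c1)Oc1c(Br)ccc(O[Si](C)(C)C(C)(C)C)c1CC=C(C)C
F7 | step 11 | [(2S,3R)-3-[6-bromo-3-(tert-butyldimethylsilyloxy)-2-(3-methylbut-2-enyl)phenoxy]-2-(tert-butyldimethylsilyloxy)-3-[4-(tert-butyldimethylsilyloxy)-3,5-bis(3-methylbut-2-enyl)phenyl]propyl] 2,2-dimethylpropanoate | CC(C)(C)C(=O)OC[C@H](O[Si](C)(C)C(C)(C)C)[C@@H](c1cc(CC=C(C)C)c(O[Si](C)(C)C(C)(C)C)c(CC=C(C)C)c1)Oc1c(Br)ccc(O[Si](C)(C)C(C)(C)C)c1CC=C(C)C
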